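The route rests on cutting C2–C3 of the five-membered ring. C3 lies beta to C4, the six-ring carbon that bears the methylidene and is carried as a latent ketone, so a C3–C3a–C4 siloxycyclopropane fused to the six-membered ring is a masked C3 homoenolate. TiCl4 opens C3–C4 and the C3–Ti bond adds to the C2 aldehyde on the C7a branch: one operation closes the cyclopentane trans-fused, sets the C2 carbinol and unmasks the C4 ketone. The precursor is a 1-siloxybicyclo[4.1.0]heptane carrying the C6 ether, the C7 isopropyl group and a C7a side chain with the aldehyde and a protected carbinol.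

Key step: step 19

Remark on the chemistry: hydrindane locants (C1–C7a, as in the target) are used for all intermediates; the acetyl group is carried as an ether-protected (1R)-carbinol, because a C1 centre between an ester and a ketone would epimerise whereas an auxiliary-controlled aldol fixes it; C6 carries a 4-methoxybenzyl (PMB) ether that can direct the zinc carbenoid, the carbinol carries a chelating naphthalen-2-ylmethyl (NAP) ether, and the cyclopropanol is kept as its TBS ether.

Step 1
Reactants: 1 (2E)-4-methylpent-2-enal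
Product: 2 (2E)-4-methylpent-2-en-1-ol
Conditions: NaBH4, CeCl3·7H2O, MeOH, 0 °C
Reagents that add atoms: none
Why: Luche reduction should deliver hydride 1,2 to the enal only, so the E double bond is kept.

Step 2
Reactants: 2 (2E)-4-methylpent-2-en-1-ol
Product: 3 2-[(2E)-4-methylpent-2-en-1-yl]-4,4,5,5-tetramethyl-1,3,2-dioxaborolane (E-allylboronate)
Conditions: B2pin2, Pd(MeCN)4(BF4)2 (5 mol %), DMSO–MeOH, 50 °C
Reagents that add atoms: bis(pinacolato)diboron, CC1(C)OB(OC1(C)C)B1OC(C)(C)C(C)(C)O1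
Why: Palladium-catalysed Miyaura-type borylation of the allylic alcohol should pass through an allylpalladium intermediate that takes boron at the unhindered terminus, giving the linear E-allylboronate.

Step 3
Reactants: 4 3,3-diethoxypropan-1-ol
Product: 5 3,3-diethoxypropanal
Conditions: Dess–Martin periodinane, NaHCO3, CH2Cl2, 0 °C to rt
Reagents that add atoms: none
Why: Buffered Dess–Martin oxidation should give the aldehyde without touching the acid-labile acetal.

Step 4
Reactants: 3 E-allylboronate; 5 3,3-diethoxypropanal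
Product: 6 (3R,4S)-1,1-diethoxy-4-(propan-2-yl)hex-5-en-3-ol
Conditions: (S)-TRIP [(S)-3,3'-bis(2,4,6-triisopropylphenyl)-1,1'-binaphthyl-2,2'-diyl hydrogen phosphate] (5 mol %), 4 Å MS, toluene, −30 °C; then aqueous NaHCO3
Reagents that add atoms: none
Why: Chiral phosphoric acid-catalysed allylboration through a closed chair (Zimmerman–Traxler) transition state should turn the E-boronate into the anti pair, and the (S)-catalyst is chosen to direct the allyl group to the Si face of the aldehyde, which sets C6 (R) and C7 (S) together.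

Step 5
Reactants: 6 (3R,4S)-1,1-diethoxy-4-(propan-2-yl)hex-5-en-3-ol
Product: 7 PMB ether of 6
Conditions: NaH, PMBCl, Bu4NI (cat.), THF–DMF, 0 °C to rt
Reagents that add atoms: 4-methoxybenzyl chloride, COc1ccc(CCl)cc1
Why: Williamson etherification of the sodium alkoxide should install the benzyl-type ether that later directs the cyclopropanation; neither stereocentre is touched.

Step 6
Reactants: 7 PMB ether acetal
Product: 8 (3R,4S)-3-[(4-methoxyphenyl)methoxy]-4-(propan-2-yl)hex-5-enal
Conditions: 1 M HCl, THF, 0 °C to rt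
Reagents that add atoms: water, O
Why: Mild aqueous acid hydrolysis of the diethyl acetal should free the aldehyde, while the PMB ether survives dilute acid at low temperature.

Step 7
Reactants: 8 beta-alkoxy aldehyde
Product: 9 (5R,6S)-5-[(4-methoxyphenyl)methoxy]-6-(propan-2-yl)octa-1,7-dien-3-ol (both C3 epimers)
Conditions: CH2=CHMgBr, THF, −78 °C
Reagents that add atoms: vinylmagnesium bromide, C=C[Mg]Br
Why: Grignard addition to the aldehyde should give the divinyl substrate; the new carbinol centre forms as a mixture that is erased in step 9.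

Step 8
Reactants: 9 dienol
Product: 10 (4S,5R)-5-[(4-methoxyphenyl)methoxy]-4-(propan-2-yl)cyclohex-2-en-1-ol (both C1 epimers)
Conditions: second-generation Grubbs catalyst (H2IMes)(PCy3)Cl2Ru=CHPh (5 mol %), CH2Cl2, 40 °C
Reagents that add atoms: none
Why: Ring-closing metathesis of the 1,7-diene should close the six-membered ring at the future C3a=C7a bond with loss of ethene.

Step 9
Reactants: 10 cyclohexenol
Product: 11 (4S,5R)-5-[(4-methoxyphenyl)methoxy]-4-(propan-2-yl)cyclohex-2-en-1-one
Conditions: Dess–Martin periodinane, NaHCO3, CH2Cl2, rt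
Reagents that add atoms: none
Why: Dess–Martin oxidation of the allylic alcohol should give the enone under neutral conditions, which avoids elimination of the beta-ether towards a phenol.

Step 10
Reactants: 11 enone; 12 tert-butyl[(1-methoxyethenyl)oxy]dimethylsilane
Product: 13 methyl 2-[(1S,5R,6S)-3-[(tert-butyldimethylsilyl)oxy]-5-[(4-methoxyphenyl)methoxy]-6-(propan-2-yl)cyclohex-2-en-1-yl]acetate
Conditions: TBSOTf (10 mol %), CH2Cl2, −78 °C; then Et3N
Reagents that add atoms: none
Why: Mukaiyama–Michael addition with silyl transfer should attack C7a anti to the adjacent C7 isopropyl group and the axial C6 ether, which sets C7a and leaves the C3a=C4 enol ether regiodefined.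

Step 11
Reactants: 13 ring TBS enol ether
Product: 14 siloxycyclopropane methyl ester
Conditions: Et2Zn, CH2I2, CH2Cl2, 0 °C to rt
Reagents that add atoms: diiodomethane, ICI
Why: Simmons–Smith cyclopropanation (Furukawa reagent) of the electron-rich enol ether should be delivered by zinc coordination to the axial C6 benzyl-type ether on the lower face, opposite the C7a side chain, which sets C3a and C4 with C3 trans to the C7a branch.

Step 12
Reactants: 14 siloxycyclopropane methyl ester
Product: 15 siloxycyclopropane acetic acid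
Conditions: LiOH·H2O, THF–MeOH–H2O, rt; then 1 M HCl to pH 4
Reagents that add atoms: lithium hydroxide, [Li+].[OH-]
Why: Saponification of the methyl ester should leave the tertiary TBS ether and the PMB ether untouched.

Step 13
Reactants: 15 siloxycyclopropane acetic acid; 16 (4S)-4-benzyl-1,3-oxazolidin-2-one
Product: 18 N-acyl oxazolidinone, via mixed pivalic anhydride 17 (not isolated)
Conditions: PivCl, Et3N, THF, −20 °C; then 16, LiCl, rt
Reagents that add atoms: none
Why: N-acylation of the oxazolidinone through the mixed pivalic anhydride (LiCl–Et3N variant) should give the imide without strong base.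

Step 14
Reactants: 18 N-acyl oxazolidinone; 19 acetaldehyde
Product: 21 syn-aldol imide, via dibutylboron enolate 20 (not isolated)
Conditions: Bu2BOTf, iPr2NEt, CH2Cl2, −78 to 0 °C; then 19, −78 to 0 °C; pH 7 buffer, MeOH, H2O2
Reagents that add atoms: none
Why: Evans syn aldol reaction through the Z-boron enolate and a Zimmerman–Traxler transition state should set C1 and the carbinol carbon under control of the auxiliary, overriding any bias of the ring.

Step 15
Reactants: 22 (naphthalen-2-yl)methanol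
Product: 23 (naphthalen-2-yl)methyl 2,2,2-trichloroacetimidate
Conditions: Cl3CCN, DBU (10 mol %), CH2Cl2, 0 °C
Reagents that add atoms: trichloroacetonitrile, N#CC(Cl)(Cl)Cl
Why: Base-catalysed addition of the alcohol to the nitrile (imidate formation) should give the alkylating agent for the next step.

Step 16
Reactants: 21 syn-aldol imide; 23 trichloroacetimidate
Product: 24 NAP ether imide
Conditions: La(OTf)3 (5 mol %), toluene, rt
Reagents that add atoms: none
Why: Lewis acid-catalysed O-alkylation with the trichloroacetimidate should protect the aldol hydroxyl without base, so that retro-aldol cleavage and epimerisation at C1 are avoided.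

Step 17
Reactants: 24 NAP ether imide
Product: 25 primary alcohol
Conditions: LiBH4, MeOH, Et2O, 0 °C
Reagents that add atoms: none
Why: Reductive cleavage of the imide with LiBH4 should release the primary alcohol and the recoverable auxiliary without touching the silyl ether.

Step 18
Reactants: 25 primary alcohol
Product: 26 siloxycyclopropane aldehyde (precursor of the key step)
Conditions: Dess–Martin periodinane, NaHCO3, CH2Cl2, 0 °C to rt
Reagents that add atoms: none
Why: Buffered Dess–Martin oxidation should give the alpha-branched aldehyde without epimerisation at C1 or loss of the beta-ether.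

Step 19
Reactants: 26 siloxycyclopropane aldehyde
Product: 28 trans-hydrindan-4-one bearing the C2 carbinol, via trichlorotitanium homoenolate 27 (not isolated)
Conditions: TiCl4 (2.5 equiv), CH2Cl2, −78 to −40 °C; then H2O
Reagents that add atoms: none
Why: Proposed new method: TiCl4 should attack the least hindered cyclopropane carbon C3 and break the oxygen-polarised C3–C4 bond with loss of TBSCl to give the C3-trichlorotitanium homoenolate 27 of the C4 ketone, whose C–Ti bond then adds to the TiCl4-chelated C2 aldehyde. The closest known reaction type is the addition to aldehydes, between molecules, of titanium homoenolates made from 1-alkoxy-1-siloxycyclopropanes and TiCl4; the ketone-derived, intramolecular form is not established. The cyclopentane closes in a 5-exo-trig mode between the trans-diequatorial C3a and C7a branches, so the trans ring fusion already fixed by the cyclopropane is kept. The new C2 centre should be controlled by the six-membered titanium chelate between the aldehyde oxygen and the NAP ether oxygen, which holds C=O syn to the ether carbon while the C7a tether sits axial on the chelate and delivers C3 to that face, giving the C2 oxygen cis to the C1 side chain (2S). The step needs cleavage of C3–C4 and not of C3–C3a, which the donor oxygen on C4 secures, and one aldehyde face, which the chelating ether on the C1 branch secures.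

Step 20
Reactants: 28 hydroxy ketone
Product: 29 4-methylidene alcohol
Conditions: Zn, CH2Br2, TiCl4, THF–CH2Cl2, 0 °C to rt
Reagents that add atoms: dibromomethane, BrCBr
Why: Takai–Lombardo methylenation is non-basic, so the ketone should become the exocyclic alkene without epimerisation at C3a or elimination of the C6 ether, and the free hydroxyl is tolerated.

Step 21
Reactants: 29 4-methylidene alcohol; 30 angelic acid
Product: 32 C2 angelate, via mixed angeloyl anhydride 31 (not isolated)
Conditions: 30, 2,4,6-Cl3C6H2COCl, Et3N, toluene, rt; then 29, 75 °C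
Reagents that add atoms: none
Why: Yamaguchi-type acylation through the preformed mixed anhydride without DMAP should esterify the C2 alcohol with retention of the Z geometry of the angeloyl group.

Step 22
Reactants: 32 C2 angelate
Product: 33 C6 alcohol
Conditions: (NH4)2Ce(NO3)6, MeCN–H2O, 0 °C
Reagents that add atoms: none
Why: Oxidative ether cleavage with the cerium reagent should remove the electron-rich PMB group while the less easily oxidised NAP ether, the angelate and the alkene remain.

Step 23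
Reactants: 30 angelic acid
Product: 34 (2Z)-2-methylbut-2-en-1-ol
Conditions: LiAlH4, Et2O, 0 °C to rt
Reagents that add atoms: none
Why: Hydride reduction of the acid with LiAlH4 should give the allylic alcohol with the Z geometry intact.

Step 24
Reactants: 34 (2Z)-2-methylbut-2-en-1-ol
Product: 35 [(2R,3S)-2,3-dimethyloxiran-2-yl]methanol
Conditions: Ti(OiPr)4 (10 mol %), D-(−)-diethyl tartrate (12 mol %), t-BuOOH, 4 Å MS, CH2Cl2, −20 °C
Reagents that add atoms: tert-butyl hydroperoxide, CC(C)(C)OO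
Why: Sharpless asymmetric epoxidation with the D-tartrate should deliver oxygen to the face of the Z-allylic alcohol that gives the (2R,3S)-epoxy alcohol, and the cis relation of methyl and hydroxymethyl follows from the alkene geometry.

Step 25
Reactants: 35 epoxy alcohol
Product: 36 (2S,3S)-2,3-dimethyloxirane-2-carboxylic acid
Conditions: TEMPO (20 mol %), PhI(OAc)2, MeCN–H2O, rt
Reagents that add atoms: water, O
Why: TEMPO-catalysed oxidation should take the primary alcohol to the acid through the aldehyde hydrate without opening the epoxide; only the priority change at C2 turns the descriptor into (2S,3S).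

Step 26
Reactants: 33 C6 alcohol; 36 (2S,3S)-2,3-dimethyloxirane-2-carboxylic acid
Product: 38 diester NAP ether, via mixed epoxyacyl anhydride 37 (not isolated)
Conditions: 36, 2,4,6-Cl3C6H2COCl, Et3N, THF, rt; then 33, DMAP, toluene, 40 °C
Reagents that add atoms: none
Why: Yamaguchi esterification through the mixed anhydride with DMAP should acylate the hindered axial C6 alcohol; the acid has no enolisable or isomerisable position.

Step 27
Reactants: 38 diester NAP ether
Product: 39 diester with free (1R)-1-hydroxyethyl group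
Conditions: DDQ, CH2Cl2–pH 7 buffer, rt
Reagents that add atoms: none
Why: Oxidative cleavage of the NAP ether with DDQ under buffered conditions should free the secondary alcohol without affecting epoxide, esters or alkene.

Step 28
Reactants: 39 diester alcohol
Product: 40 CNP0300602.1 (target)
Conditions: Dess–Martin periodinane, NaHCO3, CH2Cl2, 0 °C to rt
Reagents that add atoms: none
Why: Buffered Dess–Martin oxidation should give the methyl ketone under neutral conditions, so the C1 centre between ketone and acyloxy group is not epimerised and no beta-elimination occurs.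

Compound list

1 | (2E)-4-methylpent-2-enal | CC(C)/C=C/C=O | starting material
2 | (2E)-4-methylpent-2-en-1-ol | CC(C)/C=C/CO | intermediate
3 | 2-[(2E)-4-methylpent-2-en-1-yl]-4,4,5,5-tetramethyl-1,3,2-dioxaborolane | CC(C)/C=C/CB1OC(C)(C)C(C)(C)O1 | intermediate
4 | 3,3-diethoxypropan-1-ol | CCOC(OCC)CCO | starting material
5 | 3,3-diethoxypropanal | CCOC(OCC)CC=O | intermediate
6 | (3R,4S)-1,1-diethoxy-4-(propan-2-yl)hex-5-en-3-ol | CCOC(OCC)C[C@@H](O)[C@@H](C(C)C)C=C | intermediate
7 | 1-({[(3R,4S)-1,1-diethoxy-4-(propan-2-yl)hex-5-en-3-yl]oxy}methyl)-4-methoxybenzene | CCOC(OCC)C[C@@H](OCc1ccc(OC)cc1)[C@@H](C(C)C)C=C | intermediate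
8 | (3R,4S)-3-[(4-methoxyphenyl)methoxy]-4-(propan-2-yl)hex-5-enal | O=CC[C@@H](OCc1ccc(OC)cc1)[C@@H](C(C)C)C=C | intermediate
9 | (5R,6S)-5-[(4-methoxyphenyl)methoxy]-6-(propan-2-yl)octa-1,7-dien-3-ol (both C3 epimers) | C=CC(O)C[C@@H](OCc1ccc(OC)cc1)[C@@H](C(C)C)C=C | intermediate
10 | (4S,5R)-5-[(4-methoxyphenyl)methoxy]-4-(propan-2-yl)cyclohex-2-en-1-ol (both C1 epimers) | OC1C[C@@H](OCc2ccc(OC)cc2)[C@@H](C(C)C)C=C1 | intermediate
11 | (4S,5R)-5-[(4-methoxyphenyl)methoxy]-4-(propan-2-yl)cyclohex-2-en-1-one | O=C1C[C@@H](OCc2ccc(OC)cc2)[C@@H](C(C)C)C=C1 | intermediate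
12 | tert-butyl[(1-methoxyethenyl)oxy]dimethylsilane | C=C(OC)O[Si](C)(C)C(C)(C)C | starting material
13 | methyl 2-[(1S,5R,6S)-3-[(tert-butyldimethylsilyl)oxy]-5-[(4-methoxyphenyl)methoxy]-6-(propan-2-yl)cyclohex-2-en-1-yl]acetate | C1=C(O[Si](C)(C)C(C)(C)C)C[C@@H](OCc2ccc(OC)cc2)[C@@H](C(C)C)[C@@H]1CC(=O)OC | intermediate
14 | methyl 2-[(1R,2S,3S,4R,6R)-6-[(tert-butyldimethylsilyl)oxy]-4-[(4-methoxyphenyl)methoxy]-3-(propan-2-yl)bicyclo[4.1.0]heptan-2-yl]acetate | CC(C)(C)[Si](C)(C)O[C@]12C[C@@H](OCc3ccc(OC)cc3)[C@@H](C(C)C)[C@H](CC(=O)OC)[C@H]1C2 | intermediate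
15 | 2-[(1R,2S,3S,4R,6R)-6-[(tert-butyldimethylsilyl)oxy]-4-[(4-methoxyphenyl)methoxy]-3-(propan-2-yl)bicyclo[4.1.0]heptan-2-yl]acetic acid | CC(C)(C)[Si](C)(C)O[C@]12C[C@@H](OCc3ccc(OC)cc3)[C@@H](C(C)C)[C@H](CC(=O)O)[C@H]1C2 | intermediate
16 | (4S)-4-benzyl-1,3-oxazolidin-2-one | O=C1N[C@@H](Cc2ccccc2)CO1 | starting material
17 | 2-[(1R,2S,3S,4R,6R)-6-[(tert-butyldimethylsilyl)oxy]-4-[(4-methoxyphenyl)methoxy]-3-(propan-2-yl)bicyclo[4.1.0]heptan-2-yl]acetic 2,2-dimethylpropanoic anhydride | CC(C)(C)[Si](C)(C)O[C@]12C[C@@H](OCc3ccc(OC)cc3)[C@@H](C(C)C)[C@H](CC(=O)OC(=O)C(C)(C)C)[C@H]1C2 | intermediate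
18 | (4S)-4-benzyl-3-{2-[(1R,2S,3S,4R,6R)-6-[(tert-butyldimethylsilyl)oxy]-4-[(4-methoxyphenyl)methoxy]-3-(propan-2-yl)bicyclo[4.1.0]heptan-2-yl]acetyl}-1,3-oxazolidin-2-one | CC(C)(C)[Si](C)(C)O[C@]12C[C@@H](OCc3ccc(OC)cc3)[C@@H](C(C)C)[C@H](CC(=O)N4[C@@H](Cc5ccccc5)COC4=O)[C@H]1C2 | intermediate
19 | acetaldehyde | CC=O | starting material
20 | dibutyl{[(1Z)-1-[(4S)-4-benzyl-2-oxo-1,3-oxazolidin-3-yl]-2-[(1R,2S,3S,4R,6R)-6-[(tert-butyldimethylsilyl)oxy]-4-[(4-methoxyphenyl)methoxy]-3-(propan-2-yl)bicyclo[4.1.0]heptan-2-yl]ethenyl]oxy}borane | CC(C)(C)[Si](C)(C)O[C@]12C[C@@H](OCc3ccc(OC)cc3)[C@@H](C(C)C)[C@H](/C=C(\OB(CCCC)CCCC)N4[C@@H](Cc5ccccc5)COC4=O)[C@H]1C2 | intermediate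
21 | (4S)-4-benzyl-3-[(2S,3R)-2-[(1R,2S,3S,4R,6R)-6-[(tert-butyldimethylsilyl)oxy]-4-[(4-methoxyphenyl)methoxy]-3-(propan-2-yl)bicyclo[4.1.0]heptan-2-yl]-3-hydroxybutanoyl]-1,3-oxazolidin-2-one | CC(C)(C)[Si](C)(C)O[C@]12C[C@@H](OCc3ccc(OC)cc3)[C@@H](C(C)C)[C@H]([C@H](C(=O)N4[C@@H](Cc5ccccc5)COC4=O)[C@@H](C)O)[C@H]1C2 | intermediate
22 | (naphthalen-2-yl)methanol | OCc1ccc2ccccc2c1 | starting material
23 | (naphthalen-2-yl)methyl 2,2,2-trichloroacetimidate | N=C(OCc1ccc2ccccc2c1)C(Cl)(Cl)Cl | intermediate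
24 | (4S)-4-benzyl-3-[(2S,3R)-2-[(1R,2S,3S,4R,6R)-6-[(tert-butyldimethylsilyl)oxy]-4-[(4-methoxyphenyl)methoxy]-3-(propan-2-yl)bicyclo[4.1.0]heptan-2-yl]-3-[(naphthalen-2-yl)methoxy]butanoyl]-1,3-oxazolidin-2-one | CC(C)(C)[Si](C)(C)O[C@]12C[C@@H](OCc3ccc(OC)cc3)[C@@H](C(C)C)[C@H]([C@H](C(=O)N4[C@@H](Cc5ccccc5)COC4=O)[C@@H](C)OCc6ccc7ccccc7c6)[C@H]1C2 | intermediate
25 | (2R,3R)-2-[(1R,2R,3S,4R,6R)-6-[(tert-butyldimethylsilyl)oxy]-4-[(4-methoxyphenyl)methoxy]-3-(propan-2-yl)bicyclo[4.1.0]heptan-2-yl]-3-[(naphthalen-2-yl)methoxy]butan-1-ol | CC(C)(C)[Si](C)(C)O[C@]12C[C@@H](OCc3ccc(OC)cc3)[C@@H](C(C)C)[C@H]([C@H](CO)[C@@H](C)OCc6ccc7ccccc7c6)[C@H]1C2 | intermediate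
26 | (2S,3R)-2-[(1R,2S,3S,4R,6R)-6-[(tert-butyldimethylsilyl)oxy]-4-[(4-methoxyphenyl)methoxy]-3-(propan-2-yl)bicyclo[4.1.0]heptan-2-yl]-3-[(naphthalen-2-yl)methoxy]butanal | CC(C)(C)[Si](C)(C)O[C@]12C[C@@H](OCc3ccc(OC)cc3)[C@@H](C(C)C)[C@H]([C@H](C=O)[C@@H](C)OCc6ccc7ccccc7c6)[C@H]1C2 | intermediate
27 | trichloro{[(1R,2R,3S,4R)-4-[(4-methoxyphenyl)methoxy]-2-[(2S,3R)-3-[(naphthalen-2-yl)methoxy]-1-oxobutan-2-yl]-6-oxo-3-(propan-2-yl)cyclohexyl]methyl}titanium | Cl[Ti](Cl)(Cl)C[C@H]1C(=O)C[C@@H](OCc2ccc(OC)cc2)[C@@H](C(C)C)[C@@H]1[C@H](C=O)[C@@H](C)OCc3ccc4ccccc4c3 | intermediate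
28 | (1R,2S,3aR,6R,7S,7aR)-2-hydroxy-6-[(4-methoxyphenyl)methoxy]-1-[(1R)-1-[(naphthalen-2-yl)methoxy]ethyl]-7-(propan-2-yl)octahydro-4H-inden-4-one | O=C1C[C@@H](OCc3ccc(OC)cc3)[C@@H](C(C)C)[C@@H]2[C@@H]([C@@H](C)OCc4ccc5ccccc5c4)[C@@H](O)C[C@@H]12 | intermediate
29 | (1R,2S,3aR,6R,7S,7aR)-6-[(4-methoxyphenyl)methoxy]-4-methylidene-1-[(1R)-1-[(naphthalen-2-yl)methoxy]ethyl]-7-(propan-2-yl)octahydro-1H-inden-2-ol | C=C1C[C@@H](OCc3ccc(OC)cc3)[C@@H](C(C)C)[C@@H]2[C@@H]([C@@H](C)OCc4ccc5ccccc5c4)[C@@H](O)C[C@@H]12 | intermediate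
30 | angelic acid, (2Z)-2-methylbut-2-enoic acid | C/C=C(/C)C(=O)O | starting material
31 | (2Z)-2-methylbut-2-enoic 2,4,6-trichlorobenzoic anhydride | C/C=C(/C)C(=O)OC(=O)c1c(Cl)cc(Cl)cc1Cl | intermediate
32 | (1S,2S,3aR,6R,7S,7aR)-6-[(4-methoxyphenyl)methoxy]-4-methylidene-1-[(1R)-1-[(naphthalen-2-yl)methoxy]ethyl]-7-(propan-2-yl)octahydro-1H-inden-2-yl (2Z)-2-methylbut-2-enoate | C=C1C[C@@H](OCc3ccc(OC)cc3)[C@@H](C(C)C)[C@@H]2[C@@H]([C@@H](C)OCc4ccc5ccccc5c4)[C@@H](OC(=O)/C(C)=C\C)C[C@@H]12 | intermediate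
33 | (1S,2S,3aR,6R,7S,7aR)-6-hydroxy-4-methylidene-1-[(1R)-1-[(naphthalen-2-yl)methoxy]ethyl]-7-(propan-2-yl)octahydro-1H-inden-2-yl (2Z)-2-methylbut-2-enoate | C=C1C[C@@H](O)[C@@H](C(C)C)[C@@H]2[C@@H]([C@@H](C)OCc3ccc4ccccc4c3)[C@@H](OC(=O)/C(C)=C\C)C[C@@H]12 | intermediate
34 | (2Z)-2-methylbut-2-en-1-ol | C/C=C(/C)CO | intermediate
35 | [(2R,3S)-2,3-dimethyloxiran-2-yl]methanol | OC[C@@]1(C)O[C@H]1C | intermediate
36 | (2S,3S)-2,3-dimethyloxirane-2-carboxylic acid | OC(=O)[C@@]1(C)O[C@H]1C | intermediate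
37 | (2S,3S)-2,3-dimethyloxirane-2-carboxylic 2,4,6-trichlorobenzoic anhydride | O=C(OC(=O)c1c(Cl)cc(Cl)cc1Cl)[C@@]2(C)O[C@H]2C | intermediate
38 | (1S,2S,3aR,6R,7S,7aR)-4-methylidene-2-{[(2Z)-2-methylbut-2-enoyl]oxy}-1-[(1R)-1-[(naphthalen-2-yl)methoxy]ethyl]-7-(propan-2-yl)octahydro-1H-inden-6-yl (2S,3S)-2,3-dimethyloxirane-2-carboxylate | C=C1C[C@@H](OC(=O)[C@@]3(C)O[C@H]3C)[C@@H](C(C)C)[C@@H]2[C@@H]([C@@H](C)OCc4ccc5ccccc5c4)[C@@H](OC(=O)/C(C)=C\C)C[C@@H]12 | intermediate
39 | (1S,2S,3aR,6R,7S,7aR)-1-[(1R)-1-hydroxyethyl]-4-methylidene-2-{[(2Z)-2-methylbut-2-enoyl]oxy}-7-(propan-2-yl)octahydro-1H-inden-6-yl (2S,3S)-2,3-dimethyloxirane-2-carboxylate | C=C1C[C@@H](OC(=O)[C@@]3(C)O[C@H]3C)[C@@H](C(C)C)[C@@H]2[C@@H]([C@@H](C)O)[C@@H](OC(=O)/C(C)=C\C)C[C@@H]12 | intermediate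
40 | CNP0300602.1, (1R,2S,3aR,6R,7S,7aR)-1-acetyl-4-methylidene-2-{[(2Z)-2-methylbut-2-enoyl]oxy}-7-(propan-2-yl)octahydro-1H-inden-6-yl (2S,3S)-2,3-dimethyloxirane-2-carboxylate | C=C1C[C@@H](OC(=O)[C@@]2(C)O[C@H]2C)[C@@H](C(C)C)[C@@H]2[C@@H](C(C)=O)[C@@H](OC(=O)/C(C)=C\C)C[C@@H]12 | target

Total step count: 28. Longest linear sequence: 23 steps (1, 2, 4–14, 16–22, 26–28).

Steps most likely to fail

Step 19. The bulky silyl ether may slow the opening of the cyclopropane, the C3–Ti bond may be protonated or the benzyl-type ethers attacked before the closure, and facial control at C2 may be incomplete. The fallback sets out from 26 and uses known reactions. Hg(OAc)2 in CH2Cl2 should open the same C3–C4 bond to the acetoxymercurio ketone F1, and PdCl2 in MeCN should then give the alpha-methylene ketone F2 by beta-hydride elimination. SmI2 in THF–MeOH at −78 °C should join C2 to C3 by reductive aldehyde–enone (ketyl–olefin) cyclisation and return to 28 after protonation of the samarium enolate. In this variant the ring fusion is set by that protonation and no longer by the cyclopropane, so the epimers at C3a and C2 would have to be separated.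

Step 11. The carbenoid may be delivered to the wrong face of the enol ether if coordination to the C6 ether does not outweigh the shielding by that axial group. The fallback sets out from 13. MeLi in THF should cleave the enol silyl ether to the regiodefined lithium enolate, and alkylation with Bu3SnCH2I should occur trans to the C7a branch to give the stannyl ketone F3. TiCl4 in CH2Cl2 at −78 °C should then close the cyclopropanol F4 by attack of the C–Sn bond on the activated ketone, with loss of Bu3SnCl. Silylation with TBSOTf and 2,6-lutidine returns to 14. Here C3a is fixed by enolate alkylation and not by carbenoid delivery.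

Step 21. Acylation of the hindered C2 alcohol may be slow enough for the angeloyl group to isomerise to the tigloyl group. The fallback sets out from 29. Acylation with 2-[bis(2,2,2-trifluoroethoxy)phosphoryl]propanoic acid (DCC, DMAP, CH2Cl2) should give the phosphonate ester F5. Still–Gennari olefination with acetaldehyde (KN(SiMe3)2, 18-crown-6, THF, −78 °C) should then build the Z-trisubstituted double bond on the ester and return to 32.

Further compounds

F1 | step 19 | acetyloxy{[(1R,2R,3S,4R)-4-[(4-methoxyphenyl)methoxy]-2-[(2S,3R)-3-[(naphthalen-2-yl)methoxy]-1-oxobutan-2-yl]-6-oxo-3-(propan-2-yl)cyclohexyl]methyl}mercury | CC(=O)O[Hg]C[C@H]1C(=O)C[C@@H](OCc2ccc(OC)cc2)[C@@H](C(C)C)[C@@H]1[C@H](C=O)[C@@H](C)OCc3ccc4ccccc4c3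
F2 | step 19 | (2S,3R)-2-[(1R,2S,3R)-3-[(4-methoxyphenyl)methoxy]-6-methylidene-5-oxo-2-(propan-2-yl)cyclohexyl]-3-[(naphthalen-2-yl)methoxy]butanal | C=C1C(=O)C[C@@H](OCc2ccc(OC)cc2)[C@@H](C(C)C)[C@@H]1[C@H](C=O)[C@@H](C)OCc3ccc4ccccc4c3
F3 | step 11 | methyl 2-[(1S,2R,5R,6S)-5-[(4-methoxyphenyl)methoxy]-3-oxo-6-(propan-2-yl)-2-[(tributylstannyl)methyl]cyclohexyl]acetate | CCCC[Sn](CCCC)(CCCC)C[C@H]1C(=O)C[C@@H](OCc2ccc(OC)cc2)[C@@H](C(C)C)[C@@H]1CC(=O)OC
F4 | step 11 | methyl 2-[(1R,2S,3S,4R,6R)-6-hydroxy-4-[(4-methoxyphenyl)methoxy]-3-(propan-2-yl)bicyclo[4.1.0]heptan-2-yl]acetate | O[C@]12C[C@@H](OCc3ccc(OC)cc3)[C@@H](C(C)C)[C@H](CC(=O)OC)[C@H]1C2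
F5 | step 21 | (1S,2S,3aR,6R,7S,7aR)-6-[(4-methoxyphenyl)methoxy]-4-methylidene-1-[(1R)-1-[(naphthalen-2-yl)methoxy]ethyl]-7-(propan-2-yl)octahydro-1H-inden-2-yl 2-[bis(2,2,2-trifluoroethoxy)phosphoryl]propanoate (both epimers at the phosphonate carbon) | C=C1C[C@@H](OCc3ccc(OC)cc3)[C@@H](C(C)C)[C@@H]2[C@@H]([C@@H](C)OCc4ccc5ccccc5c4)[C@@H](OC(=O)C(C)P(=O)(OCC(F)(F)F)OCC(F)(F)F)C[C@@H]12
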